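## Structural features

The target, (2S)-5-hydroxy-8-(3-hydroxy-3-methylbutyl)-7-methoxyflavanone, is a 2-phenylchroman-4-one: aromatic ring A is fused through C4a–C8a to the dihydropyranone ring C (O1, C2, C3, C4, C4a, C8a), and the unsubstituted phenyl ring B sits on C2. Ring A carries a hydroxyl at C5 that is chelated to the C4 carbonyl, a methoxy group at C7, a saturated five-carbon chain ending in a tertiary alcohol at C8, and hydrogen only at C6. C2 is the only stereocentre (S) and has no stereogenic neighbour, but it is benzylic, bound to O1 and β to the ketone, so it is lost by retro-oxa-Michael ring opening under base or hot acid. The tertiary alcohol ionises in acid and, whenever a free phenol stands next to the chain, can close to a 2,2-dimethylchroman; the phloroglucinol-type ring A is easily oxidised and substituted at C6. The real difficulties are the regiochemistry of ring A (three differently substituted oxygens, and the chain at C8 and not C6, which depends on which ortho oxygen becomes O1) and the absolute configuration at C2, which must survive every later step. The plan exploits the fact that O1–C8a–C4a–C4 is the heterodiene of an ortho-quinone methide of ring A, while C2–C3 with ring B is a styrene, so ring C and C2 can arise in one [4+2] event on a salicylaldehyde.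

## Logic of the disconnections

16 ⇒ 15. The O–CH2Ph bond on O5 is added back. The C5 oxygen must be blocked in every earlier compound so that only one phenol can become O1, and a benzyl ether leaves under neutral conditions, which the base-labile C2 requires. Nothing is gained in skeleton, but the last step becomes a clean unmasking. The forward step must cleave this ether faster than the cyclic benzylic C2–O1 bond and must not reduce the ketone.

15 ⇒ 14. The O–Si bond on the tertiary oxygen is added back. The tertiary alcohol has to be masked while acid is present earlier in the route. The demand is a desilylation that is not basic.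

14 ⇒ 13. The C4 carbonyl is traced to C4–H plus C4–OMe. This exposes the retron of the annulation and makes the C4 stereocentre of 13 disposable. The forward step must abstract hydride at C4 and not at C2 or at the benzylic CH2 of the benzyl ether.

13 ⇒ 8 + 9 + 10. C3–C4 and O1–C2 are cut, and the C4 methoxy group goes back to 10. This removes ring C, ring B and both stereocentres at once and leaves a salicylaldehyde and two commodity chemicals. The forward step needs an acid that controls the face of attack, a single free phenol in 8, and protecting groups that tolerate that acid.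

8 ⇒ 6. The Si–O bond is cut. The demand is silylation of a tertiary alcohol while the phenol ends up free.

6 ⇒ 5. The tertiary C–O bond is cut, giving back a trisubstituted alkene. A prenyl group is the C5 unit that can be attached directly to the ring. The forward hydration must be Markovnikov and non-acidic, because the neighbouring phenol would otherwise cyclise.

5 ⇒ 4. The O–CH2Ph bond on O6 is cut. The forward step must distinguish two ortho hydroxyls, one open and one wedged between the formyl group and the chain.

4 ⇒ 2 + 3. The ring C3–CH2 bond is cut. The free ring positions of 2 are equivalent and flanked by oxygen donors, so the ring carbon can act as the nucleophile. The demand is C- over O-alkylation and mono- over dialkylation.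

2 ⇒ 1. The O4–CH3 bond is cut. The forward step must methylate only the para hydroxyl of a symmetric triol.

## Other disconnections considered

Alternative 1: The cut is C4–C4a. The acid (3S)-3-(2-bromo-3,5-dimethoxyphenoxy)-3-phenylpropanoic acid A2 would be activated as its chloride and closed with SnCl4 by intramolecular Friedel–Crafts acylation to (2S)-8-bromo-5,7-dimethoxyflavanone A1.
- In favour: C2 would come from an enantiopure benzylic alcohol by a Mitsunobu etherification, so every step is of a known type. On certainty of absolute configuration this is better than the chosen plan. The site of ring closure is fixed by the bromine, which is equal to the single free phenol of 8.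
- Against: a β-aryloxy acyl chloride under a strong Lewis acid can ionise at the benzylic C–O bond or eliminate the aryloxy group, and either would cost optical purity. A1 is not yet the target skeleton: the C8 chain must still be attached through a cross-coupling (basic conditions on a flavanone), and the C5 methyl ether must be cleaved by a Lewis acid that the tertiary alcohol tolerates poorly.
- Comparison: the chosen plan carries the complete ring A into the ring-forming step and needs only neutral or weakly acidic steps afterwards. The step count of Alternative 1 is about equal.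

Alternative 2: The cuts are O1–C8a and C4–C4a. CsF would release the aryne from 3-methoxy-5-(methoxymethoxy)-2-[3-methyl-3-(triethylsilyloxy)butyl]-6-(trimethylsilyl)phenyl trifluoromethanesulfonate A4. The alkoxide of (3S)-3-hydroxy-N-methoxy-N-methyl-3-phenylpropanamide A5 would add at C8a and the aryl anion would attack the amide, giving (2S)-7-methoxy-5-(methoxymethoxy)-8-[3-methyl-3-(triethylsilyloxy)butyl]flavanone A3.
- In favour: it is the most convergent of the four plans, and no bond to C2 is made or broken, so no asymmetric induction is needed. On both points it is better than the chosen plan. The C5 alkoxy group polarises the aryne in the required sense, with the nucleophile going to the remote carbon.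
- Against: the alkoxide of A5 is set up for retro-aldol cleavage, aliphatic alkoxides are modest aryne nucleophiles, and attack must occur next to the C8 chain. A3 would sit in basic fluoride, where reversible ring opening erodes C2. A4 is a hexasubstituted arene that needs everything 8 needs plus the silyl triflate pair.
- Comparison: on step economy Alternative 2 is clearly worse. Its acidic removal of the acetal at the end is equal in risk to the end-game chosen here.

Alternative 3: The cut is C2–C3. The appropriate enantiomer of dirhodium tetrakis(N-phthaloyl-tert-leucinate), Rh2(PTTL)4, would decompose 1-{2-(benzyloxy)-6-(tert-butyldimethylsilyloxy)-4-methoxy-3-[3-methyl-3-(triethylsilyloxy)butyl]phenyl}-2-diazoethan-1-one A7. The carbenoid at C3 would insert into a benzylic C–H bond of the ortho benzyl ether to give (2S)-5-(tert-butyldimethylsilyloxy)-7-methoxy-8-[3-methyl-3-(triethylsilyloxy)butyl]flavanone A6.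
- In favour: it is catalytic and enantioselective like the chosen plan, and it rests on a reaction class with precedent for chromanones, which is better. The ketone arrives at the right oxidation level and both silyl ethers could fall together, so the end-game is shorter by two steps, also better.
- Against: an acceptor-only carbenoid next to an ether oxygen can form the five-membered oxonium ylide and undergo a Stevens-type benzyl shift, or add to the phenyl ring of the benzyl group. Six-membered closure by insertion is the less favoured mode, and terminal diazoketones give the weakest enantiocontrol with divalent rhodium carboxylates. A7 needs the same differentiated ring A as 8, then oxidation to a hindered acid and acylation of a diazoalkane, several steps more before the key step.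
- Comparison: overall length is about equal. The risk is of the same order as in the chosen plan but lies in chemoselectivity and not in reactivity.

Key step: step 6

Assumptions (remarks on the chemistry):
- Flavan numbering (O1, C2, C3, C4, C4a, C5–C8, C8a) is used for 13–16 and benzaldehyde numbering for 1–8.
- IDPi denotes the imidodiphosphorimidate built from two like-configured 3,3'-bis[3,5-bis(trifluoromethyl)phenyl]-1,1'-bi-2-naphthol units with an N-triflyl group on each phosphorus. Its sense of induction cannot be derived from the substrate, so one calibration run settles the choice of enantiomer.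
- 12 is drawn as the E isomer. It equilibrates through its protonated form, and the C4 configuration of 13 has no consequence.

## Route

Step 1
Reactants: 1 2,4,6-trihydroxybenzaldehyde
Product: 2 2,6-dihydroxy-4-methoxybenzaldehyde
Conditions: MeI (1.05 equiv), K2CO3 (1.0 equiv), acetone, 0 °C → rt
Reagents that add atoms: iodomethane, CI
Why: Williamson etherification of the most acidic hydroxyl: the para hydroxyl is the only one that cannot hydrogen-bond to the formyl group and forms the vinylogous carboxylate first, so one equivalent of base and MeI should methylate O4. The product has a mirror plane, so the unsymmetrical 2-O-methyl isomer is easy to recognise and remove.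

Step 2
Reactants: 2 2,6-dihydroxy-4-methoxybenzaldehyde; 3 prenyl bromide (1-bromo-3-methylbut-2-ene)
Product: 4 2,6-dihydroxy-4-methoxy-3-(3-methylbut-2-en-1-yl)benzaldehyde
Conditions: aq KOH (10 %, 2 equiv), 0 °C → rt, 3 (1.0 equiv) added slowly
Reagents that add atoms: none
Why: Nuclear alkylation of an ambident phloroglucinol-type phenolate: in water the oxygens are hydrogen-bonded and the allylic bromide is attacked by the ring carbon ortho to O2 and OMe and para to O6 (C3 and C5 are equivalent), followed by tautomerisation to the phenol. Slow addition of one equivalent of 3 limits the expected side reactions, O-alkylation and dialkylation.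

Step 3
Reactants: 4 2,6-dihydroxy-4-methoxy-3-(3-methylbut-2-en-1-yl)benzaldehyde
Product: 5 6-(benzyloxy)-2-hydroxy-4-methoxy-3-(3-methylbut-2-en-1-yl)benzaldehyde
Conditions: BnBr (1.05 equiv), K2CO3 (1.1 equiv), acetone, rt
Reagents that add atoms: benzyl bromide, BrCc1ccccc1
Why: Williamson etherification under steric and chelation control: the C6 hydroxyl has only H and CHO as neighbours, whereas the C2 hydroxyl is wedged between CHO and the prenyl group, which also presses it into the hydrogen bond to the carbonyl oxygen. After the first alkylation the remaining hydroxyl is fully chelated, so a second benzylation should not follow at room temperature.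

Step 4
Reactants: 5 6-(benzyloxy)-2-hydroxy-4-methoxy-3-(3-methylbut-2-en-1-yl)benzaldehyde
Product: 6 6-(benzyloxy)-2-hydroxy-3-(3-hydroxy-3-methylbutyl)-4-methoxybenzaldehyde
Conditions: Co(acac)2 (20 mol %), PhSiH3 (2 equiv), O2 (1 atm), THF, rt
Reagents that add atoms: dioxygen, O=O
Why: Mukaiyama hydration: hydrogen atom transfer from a cobalt hydride to the trisubstituted alkene gives the tertiary radical, which is trapped by O2 and reduced by the silane to the Markovnikov tertiary alcohol. The medium is neutral, so the neighbouring phenol cannot close to a chroman, and the aryl benzyl ether and the chelated, electron-rich aldehyde should not be touched.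

Step 5
Reactants: 6 6-(benzyloxy)-2-hydroxy-3-(3-hydroxy-3-methylbutyl)-4-methoxybenzaldehyde
Product: 8 6-(benzyloxy)-2-hydroxy-4-methoxy-3-[3-methyl-3-(triethylsilyloxy)butyl]benzaldehyde, via bis(triethylsilyl) ether 7 (not isolated)
Conditions: TESOTf (2.5 equiv), 2,6-lutidine (4 equiv), CH2Cl2, −78 → 0 °C; aqueous wash; then K2CO3 (0.2 equiv), MeOH, 0 °C
Reagents that add atoms: triethylsilyl trifluoromethanesulfonate, CC[Si](CC)(CC)OS(=O)(=O)C(F)(F)F
Why: The silyl triflate silylates the hindered tertiary alcohol and, unavoidably, the phenol; the aryl silyl ether ortho to the formyl group is then cleaved selectively by brief carbonate-catalysed methanolysis, because the chelated phenoxide is a far better leaving group than a tertiary alkoxide. This restores the one free phenol the key step needs while the tertiary alcohol stays masked against ionisation.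

Step 6
Reactants: 8 6-(benzyloxy)-2-hydroxy-4-methoxy-3-[3-methyl-3-(triethylsilyloxy)butyl]benzaldehyde; 9 styrene; 10 trimethyl orthoformate
Product: 13 (2S,4S)-5-(benzyloxy)-4,7-dimethoxy-8-[3-methyl-3-(triethylsilyloxy)butyl]flavan, via dimethyl acetal 11 (not isolated), via methoxy ortho-quinone methide 12 (not isolated)
Conditions: 10 (2 equiv), IDPi (5 mol %, the enantiomer that delivers (2S,4S)-13), 5 Å MS, toluene, rt; then 9 (5 equiv), −40 → −20 °C
Reagents that add atoms: none
Why: Proposed new method: the acid first catalyses acetal exchange of 8 with 10 to give 11 and then ionises 11 with loss of methanol to the O-methyl oxocarbenium ion that is the protonated form of 12, held as a contact ion pair with the chiral anion through the phenolic O–H; the terminal carbon of 9 attacks C4 and the developing benzylic cation is captured by the phenol oxygen, an asynchronous inverse-electron-demand oxa-[4+2] cycloaddition. The closest known reactions are the achiral acid-catalysed coupling of salicylaldehydes, orthoformates and styrenes to 2,4-cis-4-alkoxyflavans and chiral phosphoric or imidodiphosphoric acid-catalysed [4+2] additions of ortho-quinone methides generated in the flask to styrenes and other electron-rich alkenes; new is their combination, an acetal-derived alkoxy-substituted cation under enantiocontrol. Ring C is closed by intermolecular [4+2] annulation, C3–C4 forming first and O1–C2 completing the six-membered ring. C2 is set by the catalyst, whose confined anion covers one face of the planar cation so that 9 approaches the open face with phenyl endo, and C4 follows from the same endo arrangement (2,4-cis), which does not matter later because C4 becomes the carbonyl carbon. Regioselectivity (phenyl on the carbon bound to oxygen) follows from the polarity of the partners, since only the benzylic carbon of 9 can carry the positive charge. Site selectivity for O1 is secured by the substrate, because the hydroxyl between the formyl group and the side chain is the only free phenol, which places the chain at C8. The step needs face selectivity and a uniform endo/exo preference together, because cis and trans adducts formed on the same face of the same cation geometry would differ at C2 and would lower the optical purity once step 7 has removed C4. The doubly donor-stabilised cation is a weak electrophile, so a strongly acidic confined catalyst, excess 9 and sieves that take up methanol are chosen, and the tertiary silyl ether and the benzyl ether should tolerate the cold, non-aqueous acid.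

Step 7
Reactants: 13 (2S,4S)-5-(benzyloxy)-4,7-dimethoxy-8-[3-methyl-3-(triethylsilyloxy)butyl]flavan
Product: 14 (2S)-5-(benzyloxy)-7-methoxy-8-[3-methyl-3-(triethylsilyloxy)butyl]flavanone
Conditions: DDQ (1.3 equiv), CH2Cl2/pH 7 phosphate buffer (10:1), 0 °C → rt
Reagents that add atoms: water, O
Why: DDQ oxidation of an electron-rich benzylic ether (the reaction type that cleaves p-methoxybenzyl ethers): hydride is abstracted from C4, which is benzylic to ring A with oxygen donors at both ortho positions and the para position and already carries the methoxy group; water adds to the oxocarbenium ion and the hemiketal loses methanol to give the ketone. The C4 stereocentre disappears and C2 is not involved; the buffer keeps the medium neutral so that neither the TES ether nor the C2–O1 bond is attacked, and the C2–H and OCH2Ph hydrogens are far less hydridic.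

Step 8
Reactants: 14 (2S)-5-(benzyloxy)-7-methoxy-8-[3-methyl-3-(triethylsilyloxy)butyl]flavanone
Product: 15 (2S)-5-(benzyloxy)-8-(3-hydroxy-3-methylbutyl)-7-methoxyflavanone
Conditions: HF·pyridine, pyridine, THF, 0 °C → rt
Reagents that add atoms: none
Why: Fluoride-mediated cleavage of the Si–O bond under weakly acidic, buffered conditions; basic fluoride sources are avoided because they would open the flavanone by E1cB (retro-oxa-Michael) and racemise C2.

Step 9
Reactants: 15 (2S)-5-(benzyloxy)-8-(3-hydroxy-3-methylbutyl)-7-methoxyflavanone
Product: 16 (2S)-5-hydroxy-8-(3-hydroxy-3-methylbutyl)-7-methoxyflavanone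
Conditions: H2 (1 atm), 10 % Pd/C, EtOAc, rt
Reagents that add atoms: none
Why: Hydrogenolysis of the aryl benzyl ether on palladium under neutral conditions; the O-benzyl bond should be cleaved much faster than the cyclic C2–O1 bond or the aryl ketone, which becomes chelated and deactivated as the C5 hydroxyl is released. The reaction is stopped when 15 is consumed, so C2 stays S.

## Compound list

1 | 2,4,6-trihydroxybenzaldehyde | O=Cc1c(O)cc(O)cc1O | starting material
2 | 2,6-dihydroxy-4-methoxybenzaldehyde | O=Cc1c(O)cc(OC)cc1O | intermediate
3 | prenyl bromide (1-bromo-3-methylbut-2-ene) | CC(C)=CCBr | starting material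
4 | 2,6-dihydroxy-4-methoxy-3-(3-methylbut-2-en-1-yl)benzaldehyde | O=Cc1c(O)cc(OC)c(CC=C(C)C)c1O | intermediate
5 | 6-(benzyloxy)-2-hydroxy-4-methoxy-3-(3-methylbut-2-en-1-yl)benzaldehyde | O=Cc1c(OCc2ccccc2)cc(OC)c(CC=C(C)C)c1O | intermediate
6 | 6-(benzyloxy)-2-hydroxy-3-(3-hydroxy-3-methylbutyl)-4-methoxybenzaldehyde | O=Cc1c(OCc2ccccc2)cc(OC)c(CCC(C)(C)O)c1O | intermediate
7 | 6-(benzyloxy)-4-methoxy-2-(triethylsilyloxy)-3-[3-methyl-3-(triethylsilyloxy)butyl]benzaldehyde | O=Cc1c(OCc2ccccc2)cc(OC)c(CCC(C)(C)O[Si](CC)(CC)CC)c1O[Si](CC)(CC)CC | intermediate (not isolated)
8 | 6-(benzyloxy)-2-hydroxy-4-methoxy-3-[3-methyl-3-(triethylsilyloxy)butyl]benzaldehyde | O=Cc1c(OCc2ccccc2)cc(OC)c(CCC(C)(C)O[Si](CC)(CC)CC)c1O | intermediate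
9 | styrene | C=Cc1ccccc1 | starting material
10 | trimethyl orthoformate | COC(OC)OC | starting material
11 | 3-(benzyloxy)-2-(dimethoxymethyl)-5-methoxy-6-[3-methyl-3-(triethylsilyloxy)butyl]phenol | COC(OC)c1c(OCc2ccccc2)cc(OC)c(CCC(C)(C)O[Si](CC)(CC)CC)c1O | intermediate (not isolated)
12 | (6E)-5-(benzyloxy)-3-methoxy-6-(methoxymethylidene)-2-[3-methyl-3-(triethylsilyloxy)butyl]cyclohexa-2,4-dien-1-one | CO/C=C1/C(=O)C(CCC(C)(C)O[Si](CC)(CC)CC)=C(OC)C=C1OCc1ccccc1 | intermediate (not isolated)
13 | (2S,4S)-5-(benzyloxy)-4,7-dimethoxy-8-[3-methyl-3-(triethylsilyloxy)butyl]flavan | COc1cc(OCc3ccccc3)c2c(c1CCC(C)(C)O[Si](CC)(CC)CC)O[C@H](c1ccccc1)C[C@@H]2OC | intermediate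
14 | (2S)-5-(benzyloxy)-7-methoxy-8-[3-methyl-3-(triethylsilyloxy)butyl]flavanone | COc1cc(OCc3ccccc3)c2c(c1CCC(C)(C)O[Si](CC)(CC)CC)O[C@H](c1ccccc1)CC2=O | intermediate
15 | (2S)-5-(benzyloxy)-8-(3-hydroxy-3-methylbutyl)-7-methoxyflavanone | COc1cc(OCc3ccccc3)c2c(c1CCC(C)(C)O)O[C@H](c1ccccc1)CC2=O | intermediate
16 | (2S)-5-hydroxy-8-(3-hydroxy-3-methylbutyl)-7-methoxyflavanone [(2S)-5-hydroxy-8-(3-hydroxy-3-methylbutyl)-7-methoxy-2-phenyl-2,3-dihydro-4H-chromen-4-one] | COc1cc(O)c2c(c1CCC(C)(C)O)O[C@H](c1ccccc1)CC2=O | target

## Step count and least certain steps

Total: 9 steps. Longest linear sequence: 9 steps, from 1 to 16; 3, 9 and 10 are purchased.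

Step 6 is the only step that goes beyond demonstrated chemistry. Three things may go wrong:
- The cycloaddition may be slow, because two alkoxy donors over-stabilise the cation. Oligomerisation of 9, or re-ionisation of the product at C4 followed by elimination or arylation by a second ring A, could then take over.
- Facial or endo/exo control may be insufficient, which would show as low optical purity at C2 after step 7.
- The TES group may be lost by acid-catalysed methanolysis.

The fallback uses known chemistry and runs from 8 to 14. Excess ethynylmagnesium bromide in THF at 0 °C adds to the aldehyde to give racemic 1-{6-(benzyloxy)-2-hydroxy-4-methoxy-3-[3-methyl-3-(triethylsilyloxy)butyl]phenyl}prop-2-yn-1-ol F1. MnO2 in CH2Cl2 oxidises it to 1-{6-(benzyloxy)-2-hydroxy-4-methoxy-3-[3-methyl-3-(triethylsilyloxy)butyl]phenyl}prop-2-yn-1-one F2. Et2NH in EtOH converts this through its enaminone, by addition–elimination of the phenol, into 5-(benzyloxy)-7-methoxy-8-[3-methyl-3-(triethylsilyloxy)butyl]-4H-chromen-4-one F3. Asymmetric 1,4-addition of phenylboronic acid to this chromone (Pd(OCOCF3)2, t-BuPyOx ligand of the antipode that gives the 2S series, NH4PF6, H2O, ClCH2CH2Cl, 60 °C) sets C2 and returns the route at 14.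

Step 3: benzylation may occur at the hindered hydroxyl or twice, because the discrimination rests only on sterics and chelation. A wrong-site ether would carry through to the 6-alkyl flavanone series. The fallback removes the question by benzylating before the chain is present and runs from 2 to 5. BnBr and K2CO3 in acetone act on symmetric 2, whose hydroxyls are equivalent, to give 2-(benzyloxy)-6-hydroxy-4-methoxybenzaldehyde F4. Copper-catalysed O-alkylation with 3-chloro-3-methylbut-1-yne (CuCl2 cat., DBU, MeCN) gives 2-(benzyloxy)-4-methoxy-6-[(2-methylbut-3-yn-2-yl)oxy]benzaldehyde F5. Semi-hydrogenation (H2, Pd/CaCO3 poisoned with Pb(OAc)2, quinoline) gives 2-(benzyloxy)-4-methoxy-6-[(2-methylbut-3-en-2-yl)oxy]benzaldehyde F6. Claisen rearrangement in toluene at 80–110 °C can deliver the allyl terminus only to the free position ortho to that oxygen, which gives 5.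

Step 2: O-alkylation and dialkylation may dominate, because the phenolate is ambident and the product is as nucleophilic as 2. The fallback replaces direct C-alkylation by O-alkylation and a sigmatropic shift and runs from 2 to 4. Mono-alkylation of the non-chelated hydroxyl with 3-chloro-3-methylbut-1-yne (CuCl2 cat., DBU, MeCN) gives 2-hydroxy-4-methoxy-6-[(2-methylbut-3-yn-2-yl)oxy]benzaldehyde F7. Semi-hydrogenation over Pb-poisoned Pd/CaCO3 gives 2-hydroxy-4-methoxy-6-[(2-methylbut-3-en-2-yl)oxy]benzaldehyde F8. Claisen rearrangement on warming returns the route at 4.

Step 7: hydride abstraction may be sluggish if the peri benzyloxy group holds the C4–H bond in the plane of ring A. Over-oxidation with dehydrogenation across C2–C3 would destroy the stereocentre, and oxidative loss of the benzyl group is also possible. The fallback replaces hydride abstraction by solvolysis and alcohol oxidation and runs from 13 to 15. Catalytic TsOH in THF/H2O at 0 °C under high dilution exchanges the C4 methoxy group for hydroxyl and removes the TES group, giving (2S)-5-(benzyloxy)-8-(3-hydroxy-3-methylbutyl)-7-methoxyflavan-4-ol F9 as a mixture of C4 epimers. MnO2 in CH2Cl2 oxidises only the benzylic secondary alcohol and returns the route at 15.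

## Further compounds

F1 | step 6 | 1-{6-(benzyloxy)-2-hydroxy-4-methoxy-3-[3-methyl-3-(triethylsilyloxy)butyl]phenyl}prop-2-yn-1-ol (racemic) | C#CC(O)c1c(OCc2ccccc2)cc(OC)c(CCC(C)(C)O[Si](CC)(CC)CC)c1O
F2 | step 6 | 1-{6-(benzyloxy)-2-hydroxy-4-methoxy-3-[3-methyl-3-(triethylsilyloxy)butyl]phenyl}prop-2-yn-1-one | C#CC(=O)c1c(OCc2ccccc2)cc(OC)c(CCC(C)(C)O[Si](CC)(CC)CC)c1O
F3 | step 6 | 5-(benzyloxy)-7-methoxy-8-[3-methyl-3-(triethylsilyloxy)butyl]-4H-chromen-4-one | COc1cc(OCc3ccccc3)c2c(c1CCC(C)(C)O[Si](CC)(CC)CC)OC=CC2=O
F4 | step 3 | 2-(benzyloxy)-6-hydroxy-4-methoxybenzaldehyde | O=Cc1c(O)cc(OC)cc1OCc1ccccc1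
F5 | step 3 | 2-(benzyloxy)-4-methoxy-6-[(2-methylbut-3-yn-2-yl)oxy]benzaldehyde | O=Cc1c(OCc2ccccc2)cc(OC)cc1OC(C)(C)C#C
F6 | step 3 | 2-(benzyloxy)-4-methoxy-6-[(2-methylbut-3-en-2-yl)oxy]benzaldehyde | O=Cc1c(OCc2ccccc2)cc(OC)cc1OC(C)(C)C=C
F7 | step 2 | 2-hydroxy-4-methoxy-6-[(2-methylbut-3-yn-2-yl)oxy]benzaldehyde | O=Cc1c(O)cc(OC)cc1OC(C)(C)C#C
F8 | step 2 | 2-hydroxy-4-methoxy-6-[(2-methylbut-3-en-2-yl)oxy]benzaldehyde | O=Cc1c(O)cc(OC)cc1OC(C)(C)C=C
F9 | step 7 | (2S)-5-(benzyloxy)-8-(3-hydroxy-3-methylbutyl)-7-methoxyflavan-4-ol (mixture of C4 epimers) | COc1cc(OCc3ccccc3)c2c(c1CCC(C)(C)O)O[C@H](c1ccccc1)CC2O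
A1 | alternative 1 | (2S)-8-bromo-5,7-dimethoxyflavanone | COc1cc(OC)c2c(c1Br)O[C@H](c1ccccc1)CC2=O
A2 | alternative 1 | (3S)-3-(2-bromo-3,5-dimethoxyphenoxy)-3-phenylpropanoic acid | COc1cc(OC)c(Br)c(O[C@H](c2ccccc2)CC(=O)O)c1
A3 | alternative 2 | (2S)-7-methoxy-5-(methoxymethoxy)-8-[3-methyl-3-(triethylsilyloxy)butyl]flavanone | COc1cc(OCOC)c2c(c1CCC(C)(C)O[Si](CC)(CC)CC)O[C@H](c1ccccc1)CC2=O
A4 | alternative 2 | 3-methoxy-5-(methoxymethoxy)-2-[3-methyl-3-(triethylsilyloxy)butyl]-6-(trimethylsilyl)phenyl trifluoromethanesulfonate | COCOc1cc(OC)c(CCC(C)(C)O[Si](CC)(CC)CC)c(OS(=O)(=O)C(F)(F)F)c1[Si](C)(C)C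
A5 | alternative 2 | (3S)-3-hydroxy-N-methoxy-N-methyl-3-phenylpropanamide | CON(C)C(=O)C[C@H](O)c1ccccc1
A6 | alternative 3 | (2S)-5-(tert-butyldimethylsilyloxy)-7-methoxy-8-[3-methyl-3-(triethylsilyloxy)butyl]flavanone | COc1cc(O[Si](C)(C)C(C)(C)C)c2c(c1CCC(C)(C)O[Si](CC)(CC)CC)O[C@H](c1ccccc1)CC2=O
A7 | alternative 3 | 1-{2-(benzyloxy)-6-(tert-butyldimethylsilyloxy)-4-methoxy-3-[3-methyl-3-(triethylsilyloxy)butyl]phenyl}-2-diazoethan-1-one | [N-]=[N+]=CC(=O)c1c(O[Si](C)(C)C(C)(C)C)cc(OC)c(CCC(C)(C)O[Si](CC)(CC)CC)c1OCc1ccccc1
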